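The route rests on disconnecting C1–C10 of ring A. In one operation, hydrogen-atom transfer to an exocyclic C10 methylene creates the tertiary C10 radical (and the C20 methyl), which closes ring A onto a C1 aldehyde tosylhydrazone. Loss of sulfinate and N2 then leaves the bare C1 methylene, so the quaternary C10 and the trans A/B fusion are set without any residual activating group. The step exploits the angular-methyl quaternary C10 flanked by the unfunctionalised C1–C3 methylenes. Its precursor is a monocyclic ring B from (S)-carvone carrying the C4 gem-dimethyl tether, a C9 carbinol and C10=CH2; the C9 oxygen later delivers the C8=C9 alkene and side chain.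

Key step: step 5

Remark: labdane numbering is used for all intermediates (ring A C1–C5/C10, ring B C5–C10, C17 on C8, C18/C19 on C4, C20 on C10, side chain C11–C16). Compounds 1, 2, 16 and 22 are taken as commercial.

Step 1
Reactants: 1 (S)-(+)-carvone; 2 acrylonitrile
Product: 3 4-methyl-4-[(1S)-4-methyl-5-oxocyclohex-3-en-1-yl]pentanenitrile
Conditions: Fe(acac)3 (30 mol%), PhSiH3, EtOH/(CH2OH)2, 60 °C
Reagents that add atoms: none
Why: Iron-hydride hydrogen-atom transfer (Mukaiyama type) to the 1,1-disubstituted isopropenyl alkene should give the tertiary C4 radical, which adds to acrylonitrile in a Giese reaction (reductive olefin coupling) to build the quaternary C4 and the C3–C2–C1 chain, while the less reactive conjugated enone and the C5 stereocentre stay untouched.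

Step 2
Reactants: 3 4-methyl-4-[(1S)-4-methyl-5-oxocyclohex-3-en-1-yl]pentanenitrile
Product: 7 4-methyl-4-[(1R)-4-methyl-2-methylidene-3-oxocyclohex-4-en-1-yl]pentanenitrile, via lithium dienolate 4 (not isolated), via Mannich base 5 (not isolated), via amine oxide 6 (not isolated)
Conditions: LiN(i-Pr)2, THF, −78 °C; Me2N=CH2 I, −78 °C → rt; crude amine, mCPBA, NaHCO3, CH2Cl2, 0 °C → rt; product used at once
Reagents that add atoms: N,N-dimethylmethyleneiminium iodide, C[N+](C)=C.[I-]
Why: Kinetic α'-deprotonation at C10, Mannich reaction of the cross-conjugated dienolate with the iminium salt and Cope elimination of the derived amine oxide should install the exocyclic C10 methylene under near-neutral conditions that spare the C5 centre (the transient C10 centre is lost).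

Step 3
Reactants: 7 4-methyl-4-[(1R)-4-methyl-2-methylidene-3-oxocyclohex-4-en-1-yl]pentanenitrile
Product: 8 4-[(1R,3R)-3-hydroxy-4-methyl-2-methylidenecyclohex-4-en-1-yl]-4-methylpentanal
Conditions: i-Bu2AlH (3.5 equiv), CH2Cl2, −78 → −20 °C; then H2O, aqueous sodium potassium tartrate, rt
Reagents that add atoms: water, O
Why: DIBAL-H should reduce the cross-conjugated ketone 1,2 by axial hydride delivery, giving the equatorial C9 carbinol cis to the C5 substituent as in the reduction of carvone to cis-carveol, and take the nitrile to the N-aluminio aldimine (partial nitrile reduction), which water hydrolyses on the buffered work-up to the C1 aldehyde, the aldehyde oxygen coming from water and the nitrogen leaving as ammonia (any C9 epimer converges at 13).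

Step 4
Reactants: 8 4-[(1R,3R)-3-hydroxy-4-methyl-2-methylidenecyclohex-4-en-1-yl]-4-methylpentanal
Product: 9 4-methyl-N'-[(1E)-4-[(1R,3R)-3-hydroxy-4-methyl-2-methylidenecyclohex-4-en-1-yl]-4-methylpentylidene]benzenesulfonohydrazide
Conditions: TsNHNH2 (1.05 equiv), EtOH, rt
Reagents that add atoms: p-toluenesulfonyl hydrazide, Cc1ccc(cc1)S(=O)(=O)NN
Why: Hydrazone formation by condensation at the unhindered aldehyde should be fast and chemoselective, and sets only the E C=N geometry.

Step 5
Reactants: 9 4-methyl-N'-[(1E)-4-[(1R,3R)-3-hydroxy-4-methyl-2-methylidenecyclohex-4-en-1-yl]-4-methylpentylidene]benzenesulfonohydrazide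
Product: 12 (1R,4aR,8aR)-2,5,5,8a-tetramethyl-1,4,4a,5,6,7,8,8a-octahydronaphthalen-1-ol, via cyclised tosylhydrazine 10 (not isolated), via alkyl diazene 11 (not isolated)
Conditions: Fe(acac)3 (30 mol%), PhSiH3 (2.5 equiv), EtOH, 60 °C; then Et3N, 80 °C
Reagents that add atoms: none
Why: Hydrogen-atom transfer from the iron hydride formed from Fe(acac)3 and PhSiH3 to the exocyclic C10=CH2 should give the tertiary C10 radical (the added hydrogen completes the C20 methyl), which adds to the C1 carbon of the tosylhydrazone; reduction of the hydrazinyl radical gives 10, and Et3N then expels sulfinate to give diazene 11, which loses N2 and leaves C1 as a methylene. The closest known reaction type is the iron-hydride reductive alkylation of unactivated alkenes with tosylhydrazones (HAT-initiated Giese-type addition to C=N, then base-induced loss of sulfinate and N2), run here intramolecularly. Ring A closes in the 6-exo-trig mode onto C=N. The new quaternary stereocentre C10 is controlled by C5: ring B should sit in the half-chair with the C5 tether and the cis C9 hydroxyl both equatorial, and closure through the chair-like transition state places the new C1–C10 bond equatorial on ring B, on the face of H-5, so the C20 methyl ends anti to H-5 (trans fusion). The cis fusion would need the tether or the new bond axial. The step needs HAT at the 1,1-disubstituted alkene rather than at the trisubstituted C7=C8 alkene, which the higher reactivity of terminal 1,1-disubstituted alkenes secures, and cyclisation faster than quenching of the radical, which the tethered electrophilic C=N acceptor secures.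

Step 6
Reactants: 12 (1R,4aR,8aR)-2,5,5,8a-tetramethyl-1,4,4a,5,6,7,8,8a-octahydronaphthalen-1-ol
Product: 13 (4aR,8aR)-2,5,5,8a-tetramethyl-4a,5,6,7,8,8a-hexahydronaphthalen-1(4H)-one
Conditions: DMP, NaHCO3, CH2Cl2, 0 °C → rt
Reagents that add atoms: none
Why: Dess–Martin oxidation of the allylic alcohol should give the enone without alkene migration and erases the C9 stereocentre.

Step 7
Reactants: 13 (4aR,8aR)-2,5,5,8a-tetramethyl-4a,5,6,7,8,8a-hexahydronaphthalen-1(4H)-one
Product: 15 (4aR,8aR)-2,5,5,8a-tetramethyl-3,4,4a,5,6,7,8,8a-octahydronaphthalen-1-yl trifluoromethanesulfonate, via lithium enolate 14 (not isolated)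
Conditions: LiB(s-Bu)3H, THF, −78 °C; then N-(5-chloro-2-pyridyl)bis(trifluoromethanesulfonimide), −78 → 0 °C
Reagents that add atoms: N-(5-chloro-2-pyridyl)bis(trifluoromethanesulfonimide), FC(F)(F)S(=O)(=O)N(c1ccc(Cl)cn1)S(=O)(=O)C(F)(F)F
Why: Conjugate hydride reduction of the enone, whose β-carbon C7 carries no substituent and whose carbonyl is shielded by the quaternary C10, should give the C8=C9 enolate regiospecifically, and O-triflation (enolate trapping) fixes the position of the future tetrasubstituted alkene.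

Step 8
Reactants: 16 methyl hydrogen (R)-3-methylglutarate
Product: 17 methyl (3R)-5-hydroxy-3-methylpentanoate
Conditions: BH3·SMe2, THF, 0 °C → rt; MeOH quench
Reagents that add atoms: none
Why: Borane reduces carboxylic acids much faster than esters (chemoselective borane reduction), so only the acid terminus should be reduced, with the C13 stereocentre untouched.

Step 9
Reactants: 17 methyl (3R)-5-hydroxy-3-methylpentanoate
Product: 18 methyl (3S)-5-iodo-3-methylpentanoate
Conditions: I2, PPh3, imidazole, CH2Cl2, 0 °C → rt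
Reagents that add atoms: iodine, II
Why: Appel-type iodination should convert the primary alcohol to the iodide under neutral conditions that avoid lactonisation (the descriptor changes only through the priority rules).

Step 10
Reactants: 15 (4aR,8aR)-2,5,5,8a-tetramethyl-3,4,4a,5,6,7,8,8a-octahydronaphthalen-1-yl trifluoromethanesulfonate; 18 methyl (3S)-5-iodo-3-methylpentanoate
Product: 20 methyl (3R)-3-methyl-5-[(4aR,8aR)-2,5,5,8a-tetramethyl-3,4,4a,5,6,7,8,8a-octahydronaphthalen-1-yl]pentanoate, via alkylzinc iodide 19 (not isolated)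
Conditions: Zn dust, LiCl, THF, 40 °C; then 15, Pd(dppf)Cl2 (5 mol%), THF/DMA, 60 °C
Reagents that add atoms: none
Why: Zinc insertion into the primary iodide gives an ester-tolerant alkylzinc reagent, and Negishi coupling with the alkenyl triflate should form the C9–C11 bond with the alkene fixed at C8=C9, as known for 2,6,6-trimethylcyclohexenyl triflates.

Step 11
Reactants: 20 methyl (3R)-3-methyl-5-[(4aR,8aR)-2,5,5,8a-tetramethyl-3,4,4a,5,6,7,8,8a-octahydronaphthalen-1-yl]pentanoate
Product: 21 (3R)-3-methyl-5-[(4aR,8aR)-2,5,5,8a-tetramethyl-3,4,4a,5,6,7,8,8a-octahydronaphthalen-1-yl]pentanoic acid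
Conditions: LiOH·H2O, THF/MeOH/H2O, 40 °C; then 1 M HCl
Reagents that add atoms: lithium hydroxide, [Li+].[OH-]
Why: Saponification of the unhindered methyl ester should proceed without affecting the tetrasubstituted alkene or the stereocentres.

Step 12
Reactants: 21 (3R)-3-methyl-5-[(4aR,8aR)-2,5,5,8a-tetramethyl-3,4,4a,5,6,7,8,8a-octahydronaphthalen-1-yl]pentanoic acid; 22 (S)-glycidol
Product: 23 [(2R)-oxiran-2-yl]methyl (3R)-3-methyl-5-[(4aR,8aR)-2,5,5,8a-tetramethyl-3,4,4a,5,6,7,8,8a-octahydronaphthalen-1-yl]pentanoate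
Conditions: DCC, DMAP (10 mol%), CH2Cl2, 0 °C → rt
Reagents that add atoms: none
Why: Steglich esterification at the primary hydroxyl of glycidol should give the glycidyl ester without touching the epoxide stereocentre (S becomes R only through the priority rules).

Step 13
Reactants: 23 [(2R)-oxiran-2-yl]methyl (3R)-3-methyl-5-[(4aR,8aR)-2,5,5,8a-tetramethyl-3,4,4a,5,6,7,8,8a-octahydronaphthalen-1-yl]pentanoate
Product: 24 (2R)-3-(acetyloxy)-2-hydroxypropyl (3R)-3-methyl-5-[(4aR,8aR)-2,5,5,8a-tetramethyl-3,4,4a,5,6,7,8,8a-octahydronaphthalen-1-yl]pentanoate (CNP0137802.3)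
Conditions: AcOH (1.5 equiv), racemic (salen)Co(OAc) [salen = N,N'-bis(3,5-di-tert-butylsalicylidene)cyclohexane-1,2-diaminate] (5 mol%), i-Pr2NEt, t-BuOMe, rt
Reagents that add atoms: acetic acid, CC(=O)O
Why: Cobalt–salen-catalysed SN2 opening of the terminal epoxide carbon by the carboxylic acid (regioselective acidolysis of a glycidyl ester) should place the acetate on the primary carbon and free the C2 hydroxyl without touching the stereocentre, under conditions mild enough to suppress acyl migration.

Compound list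
1 | (S)-(+)-carvone | CC1=CC[C@@H](CC1=O)C(C)=C | starting material
2 | acrylonitrile | C=CC#N | starting material
3 | 4-methyl-4-[(1S)-4-methyl-5-oxocyclohex-3-en-1-yl]pentanenitrile | CC1=CC[C@@H](CC1=O)C(C)(C)CCC#N | intermediate
4 | lithium cross-conjugated dienolate of 3 (C9–OLi, C9=C10) | CC1=CC[C@@H](C=C1O[Li])C(C)(C)CCC#N | intermediate (not isolated)
5 | 4-[(1S,2S)-2-[(dimethylamino)methyl]-4-methyl-3-oxocyclohex-4-en-1-yl]-4-methylpentanenitrile (Mannich base) | CC1=CC[C@@H]([C@@H](CN(C)C)C1=O)C(C)(C)CCC#N | intermediate (not isolated)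
6 | N-oxide of 5 | CC1=CC[C@@H]([C@@H](C[N+](C)(C)[O-])C1=O)C(C)(C)CCC#N | intermediate (not isolated)
7 | 4-methyl-4-[(1R)-4-methyl-2-methylidene-3-oxocyclohex-4-en-1-yl]pentanenitrile | CC1=CC[C@@H](C(=C)C1=O)C(C)(C)CCC#N | intermediate
8 | 4-[(1R,3R)-3-hydroxy-4-methyl-2-methylidenecyclohex-4-en-1-yl]-4-methylpentanal | CC1=CC[C@@H](C(=C)[C@@H]1O)C(C)(C)CCC=O | intermediate
9 | 4-methyl-N'-[(1E)-4-[(1R,3R)-3-hydroxy-4-methyl-2-methylidenecyclohex-4-en-1-yl]-4-methylpentylidene]benzenesulfonohydrazide | CC1=CC[C@@H](C(=C)[C@@H]1O)C(C)(C)CC/C=N/NS(=O)(=O)c2ccc(C)cc2 | intermediate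
10 | cyclised N-alkyl-N'-tosylhydrazine (trans-decalin, hydrazine on C1, C1 epimers) | O[C@@H]1C(C)=CC[C@@H]2C(C)(C)CCC(NNS(=O)(=O)c3ccc(C)cc3)[C@@]12C | intermediate (not isolated)
11 | C1 alkyl diazene (C1 epimers) | O[C@@H]1C(C)=CC[C@@H]2C(C)(C)CCC(N=N)[C@@]12C | intermediate (not isolated)
12 | (1R,4aR,8aR)-2,5,5,8a-tetramethyl-1,4,4a,5,6,7,8,8a-octahydronaphthalen-1-ol | O[C@@H]1C(C)=CC[C@@H]2C(C)(C)CCC[C@@]12C | intermediate
13 | (4aR,8aR)-2,5,5,8a-tetramethyl-4a,5,6,7,8,8a-hexahydronaphthalen-1(4H)-one | O=C1C(C)=CC[C@@H]2C(C)(C)CCC[C@@]12C | intermediate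
14 | lithium (4aR,8aR)-2,5,5,8a-tetramethyl-3,4,4a,5,6,7,8,8a-octahydronaphthalen-1-olate | [Li]OC1=C(C)CC[C@@H]2C(C)(C)CCC[C@@]12C | intermediate (not isolated)
15 | (4aR,8aR)-2,5,5,8a-tetramethyl-3,4,4a,5,6,7,8,8a-octahydronaphthalen-1-yl trifluoromethanesulfonate | FC(F)(F)S(=O)(=O)OC1=C(C)CC[C@@H]2C(C)(C)CCC[C@@]12C | intermediate
16 | methyl hydrogen (R)-3-methylglutarate [(3R)-5-methoxy-3-methyl-5-oxopentanoic acid] | COC(=O)C[C@H](C)CC(=O)O | starting material
17 | methyl (3R)-5-hydroxy-3-methylpentanoate | COC(=O)C[C@H](C)CCO | intermediate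
18 | methyl (3S)-5-iodo-3-methylpentanoate | COC(=O)C[C@H](C)CCI | intermediate
19 | [(3S)-5-methoxy-3-methyl-5-oxopentyl]zinc iodide | COC(=O)C[C@H](C)CC[Zn]I | intermediate (not isolated)
20 | methyl (3R)-3-methyl-5-[(4aR,8aR)-2,5,5,8a-tetramethyl-3,4,4a,5,6,7,8,8a-octahydronaphthalen-1-yl]pentanoate | COC(=O)C[C@H](C)CCC1=C(C)CC[C@@H]2C(C)(C)CCC[C@@]12C | intermediate
21 | (3R)-3-methyl-5-[(4aR,8aR)-2,5,5,8a-tetramethyl-3,4,4a,5,6,7,8,8a-octahydronaphthalen-1-yl]pentanoic acid | OC(=O)C[C@H](C)CCC1=C(C)CC[C@@H]2C(C)(C)CCC[C@@]12C | intermediate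
22 | (S)-glycidol | C1[C@@H](O1)CO | starting material
23 | [(2R)-oxiran-2-yl]methyl (3R)-3-methyl-5-[(4aR,8aR)-2,5,5,8a-tetramethyl-3,4,4a,5,6,7,8,8a-octahydronaphthalen-1-yl]pentanoate | C1[C@@H](O1)COC(=O)C[C@H](C)CCC2=C(C)CC[C@@H]3C(C)(C)CCC[C@@]23C | intermediate
24 | (2R)-3-(acetyloxy)-2-hydroxypropyl (3R)-3-methyl-5-[(4aR,8aR)-2,5,5,8a-tetramethyl-3,4,4a,5,6,7,8,8a-octahydronaphthalen-1-yl]pentanoate (CNP0137802.3) | CC(=O)OC[C@@H](O)COC(=O)C[C@H](C)CCC1=C(C)CC[C@@H]2C(C)(C)CCC[C@@]12C | target

Total step count: 13. Longest linear sequence: 11 (steps 1–7 and 10–13); steps 8–9 are the side-chain branch.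

Steps most likely to fail:

Step 5 (key step). The tertiary C10 radical may be quenched by hydrogen-atom transfer, or the allylic carbinol may undergo hydride-mediated redox isomerisation, before ring closure. The trans fusion may also erode if closure runs from the conformer with the tether axial. The fallback sets out from 8 and comes back at 12; it uses the carbonyl itself as radical acceptor and removes the C1 oxygen afterwards. Silylation of 8 (TBSCl, imidazole, DMF) should give 4-[(1R,3R)-3-[(tert-butyldimethylsilyl)oxy]-4-methyl-2-methylidenecyclohex-4-en-1-yl]-4-methylpentanal F1, whose bulky equatorial silyl ether also reinforces the ring B lock. Iron-hydride HAT-initiated radical cyclisation onto the aldehyde (Fe(acac)3, PhSiH3, EtOH, 60 °C) should close the same C1–C10 bond and give 8-[(tert-butyldimethylsilyl)oxy]-4,4,7,8a-tetramethyl-1,2,3,4,4a,5,8,8a-octahydronaphthalen-1-ol F2 as C1 carbinol epimers. NaH, CS2 and MeI should give the S-methyl xanthate F3, and Barton–McCombie deoxygenation (Bu3SnH, AIBN, toluene, 110 °C) the silyl ether tert-butyldimethyl{[(1R,4aR,8aR)-2,5,5,8a-tetramethyl-1,4,4a,5,6,7,8,8a-octahydronaphthalen-1-yl]oxy}silane F4. Bu4NF in THF then returns 12.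

Step 10. Transmetalation and reductive elimination at the hindered tetrasubstituted alkenylpalladium next to the quaternary C10 may be slow, so that protodezincation of 19 and reduction of the triflate take over. The fallback sets out from 18 and 15 and comes back at 20; it replaces the zinc reagent by a borane. Elimination of 18 with DBU (toluene, 80 °C) should give methyl (3S)-3-methylpent-4-enoate F5. Hydroboration with 9-BBN should give methyl (3R)-5-(9-borabicyclo[3.3.1]nonan-9-yl)-3-methylpentanoate F6, used in situ. B-alkyl Suzuki–Miyaura coupling with 15 (Pd(dppf)Cl2, Cs2CO3, AsPh3, DMF/THF/H2O, 60 °C) should then give 20.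

Step 2. The cross-conjugated exocyclic dienone 7 may dimerise, lose the C5 configuration through the extended enolate, or aromatise by migration of the exocyclic alkene into the ring. The fallback sets out from 3 and comes back at 8; the ketone is reduced before the methylene is unveiled, so 7 is never formed. The Mannich base 5 is made as in step 2 but isolated. Luche reduction (NaBH4, CeCl3·7H2O, MeOH, −78 °C) should give 4-[(1S,2S,3S)-2-[(dimethylamino)methyl]-3-hydroxy-4-methylcyclohex-4-en-1-yl]-4-methylpentanenitrile F7. mCPBA should give its amine oxide F8, which on warming should undergo Cope elimination to 4-[(1R,3R)-3-hydroxy-4-methyl-2-methylidenecyclohex-4-en-1-yl]-4-methylpentanenitrile F9. DIBAL-H reduction of the nitrile, followed by hydrolysis of the aldimine on buffered aqueous work-up, then gives 8.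

Further compounds
F1 | step 5 | 4-[(1R,3R)-3-[(tert-butyldimethylsilyl)oxy]-4-methyl-2-methylidenecyclohex-4-en-1-yl]-4-methylpentanal | CC1=CC[C@@H](C(=C)[C@@H]1O[Si](C)(C)C(C)(C)C)C(C)(C)CCC=O
F2 | step 5 | 8-[(tert-butyldimethylsilyl)oxy]-4,4,7,8a-tetramethyl-1,2,3,4,4a,5,8,8a-octahydronaphthalen-1-ol (trans-fused, C1 carbinol epimers) | CC(C)(C)[Si](C)(C)O[C@@H]1C(C)=CC[C@@H]2C(C)(C)CCC(O)[C@@]12C
F3 | step 5 | O-{8-[(tert-butyldimethylsilyl)oxy]-4,4,7,8a-tetramethyl-1,2,3,4,4a,5,8,8a-octahydronaphthalen-1-yl} S-methyl carbonodithioate (C1 epimers) | CC(C)(C)[Si](C)(C)O[C@@H]1C(C)=CC[C@@H]2C(C)(C)CCC(OC(=S)SC)[C@@]12C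
F4 | step 5 | tert-butyldimethyl{[(1R,4aR,8aR)-2,5,5,8a-tetramethyl-1,4,4a,5,6,7,8,8a-octahydronaphthalen-1-yl]oxy}silane | CC(C)(C)[Si](C)(C)O[C@@H]1C(C)=CC[C@@H]2C(C)(C)CCC[C@@]12C
F5 | step 10 | methyl (3S)-3-methylpent-4-enoate | COC(=O)C[C@H](C)C=C
F6 | step 10 | methyl (3R)-5-(9-borabicyclo[3.3.1]nonan-9-yl)-3-methylpentanoate | COC(=O)C[C@H](C)CCB1C2CCCC1CCC2
F7 | step 2 | 4-[(1S,2S,3S)-2-[(dimethylamino)methyl]-3-hydroxy-4-methylcyclohex-4-en-1-yl]-4-methylpentanenitrile | CC1=CC[C@@H]([C@@H](CN(C)C)[C@@H]1O)C(C)(C)CCC#N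
F8 | step 2 | N-oxide of F7 | CC1=CC[C@@H]([C@@H](C[N+](C)(C)[O-])[C@@H]1O)C(C)(C)CCC#N
F9 | step 2 | 4-[(1R,3R)-3-hydroxy-4-methyl-2-methylidenecyclohex-4-en-1-yl]-4-methylpentanenitrile | CC1=CC[C@@H](C(=C)[C@@H]1O)C(C)(C)CCC#N
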